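## Numbering used throughout

Atom labels follow the benzofuran numbering of the target (O1, C2, C3, C3a, C4, C5, C6, C7, C7a). The same labels are used for the atoms they become in every intermediate.

Compounds: 1 eugenol; 2 propanoic acid; 3 ortho-quinol propanoate; 4 silyl ketene acetal; 5 silyl ester; 6 dienone acid; 7 aryl Grignard reagent; 8 acid chloride; 9 dienone aryl ketone; 10 cyclic methyl ketal; 11 oxocarbenium ion; 12 target.

## Analysis of the target

Target 12 is a cis-fused 3,3a,7,7a-tetrahydro-1-benzofuran-6(2H)-one. An oxolane ring (O1–C2–C3–C3a–C7a) shares the C3a–C7a bond with a cyclohexenone ring (C3a–C4=C5(OMe)–C6(=O)–C7–C7a). It has four contiguous stereocentres: C2 (S, aryl), C3 (R, methyl), C3a (R, quaternary, allyl) and C7a (S). H-2, H-3, H-7a and the allyl group lie on one face of the oxolane; the aryl group, the methyl group and both bonds into the carbocycle lie on the other, concave face. The aryl and methyl groups are therefore cis to each other and the methyl is trans to the allyl.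

The feature that drives the plan is that the carbocycle is a dearomatised eugenol. The allyl on C3a, the methoxy on C5 and the oxygen on C6 stand exactly as the allyl, methoxy and hydroxy groups of 1. The one extra ring C–C bond, C3–C3a, sits para to the C6 oxygen and at the end of the allylic system O–C5–C4=C3a, which invites a [3,3] shift from an oxygen on C5.

The C7a–O1 bond is β to the C6 carbonyl, so it is an oxa-Michael retron and is labile. Other sensitive groups are the electron-rich benzylic ether at C2 (ionises with acid), the 1,5-diene allyl–C3a–C4=C5 (Cope shift) and the terminal alkene, which rules out hydrogenation. The difficulty is the quaternary C3a beside C3, the cis aryl/methyl pair on the concave face, and absolute control in a molecule that offers no obvious handle.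

## Retrosynthetic reasoning

**12 ⇒ 9 (O1–C7a and C2–H).** The C7a–O1 bond is cut as an oxa-Michael addition onto the unsubstituted enone arm of a cross-conjugated dienone, and the C2–H bond as hydride addition to a 2-aryl oxocarbenium ion (11, reached through ketal 10). Keeping C2 at the ketone level in 9 is deliberate. C3 is then α to a carbonyl or an oxocarbenium carbon and can equilibrate, C7a is forced by the cis ring fusion, and C2 is set by the direction of hydride attack. The only stereocentre that 9 has to carry is the quaternary C3a; the forward step must create three stereocentres from that one.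

**9 ⇒ 6 + 7 (C2–aryl).** The aryl ketone is cut at the C2–aryl bond to acid 6 and the aryl nucleophile 7. A palladium-catalysed acylation of an arylzinc reagent is chosen because the dienone of 6 tolerates it, whereas a lactone or ester cannot be arylated with an aryllithium beside this ketone.

**6 ⇒ 3 (C3–C3a).** The bond between the side chain and the quaternary carbon is cut as an ester-enolate [3,3] shift (via 4 and 5). In 3 the propanoate hangs on C5 through oxygen, and C5–C4=C3a is the allylic system. The forward rearrangement moves the propanoate α-carbon from the C5 oxygen to C3a, makes the quaternary centre at the allyl-bearing carbon, and turns the linear dienone into the 2-methoxy cross-conjugated dienone. It transfers the configuration of the C5 ketal centre to C3a. Cutting here gives a precursor that is simply eugenol oxidised once.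

**3 ⇒ 1 + 2 (C5–O).** The acyloxy group on the methoxy-bearing ortho carbon is introduced by Wessely-type oxidative dearomatisation of 1 with 2 as the nucleophile. This is the only place where absolute configuration has to be induced.

## Alternatives that were turned down

**Alternative 1:** the textbook, biomimetic cut.
- Disconnection: O1–C7a (oxa-Michael) and C3a–allyl, from an acyclic phenol with the C2/C3 pair already in place, (1S,2R)-1-(3,4-dimethoxyphenyl)-2-(4-hydroxy-3-methoxyphenyl)propan-1-ol A1.
- Forward key step: oxidative dearomatisation of A1 by a trivalent-iodine oxidant with an allylsilane to give the dienone alcohol A2, which closes by oxa-Michael addition.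
- Turned down because the quaternary carbon would form by intermolecular attack on a planar phenoxonium ion whose only bias is the acyclic C3 centre, so both faces react. Attack at the methoxy-bearing and the free ortho carbon also competes. The syn C2/C3 pair must first be made in separate asymmetric steps. The result is five to six steps around an unselective key step.

**Alternative 2:** cationic cycloaddition.
- Disconnection: O1–C2 and C3–C3a together.
- Forward key step: acid-promoted addition of an allyl-methoxy-para-quinone monoketal to (Z)-1,2-dimethoxy-4-(prop-1-en-1-yl)benzene to give the dienone A3, then conjugate reduction of C7=C7a.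
- Turned down because the addition is stepwise through a benzylic cation, which loses the alkene geometry and favours the trans aryl/methyl pair. It is racemic and bridged adducts compete. A3 has the wrong oxidation level at C7a, and there is no chemoselective way to deliver hydride to the β-carbon of a vinylogous ester beside a more reactive methoxy-enone and a terminal alkene.

**Alternative 3:** allylation on a non-aromatic ring.
- Disconnection: C3a–allyl.
- Forward key step: palladium-catalysed decarboxylative asymmetric allylic alkylation of a vinylogous-ester β-keto ester to A4, followed by Stork–Danheiser transposition and desaturation to reach a dienone of type 9.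
- Turned down because it needs nine to ten steps. The aryl ketone has to be protected through the hydride step, the second enone arm has to be dehydrogenated late, and the oxygen pattern that eugenol supplies for free has to be assembled.

Key step: step 2

Assumption: the lactamide iodoarene is used as the antipode that gives (S)-3.

## Route

Step 1
Reactants: 1 2-methoxy-4-(prop-2-en-1-yl)phenol (eugenol); 2 propanoic acid
Product: 3 (1S)-1-methoxy-6-oxo-3-(prop-2-en-1-yl)cyclohexa-2,4-dien-1-yl propanoate
Conditions: C2-symmetric 2,2′-[(2-iodo-1,3-phenylene)bis(oxy)]bis[N-(2,4,6-trimethylphenyl)propanamide] (10 mol %, enantiomer chosen for the required face), 3-ClC6H4CO3H, EtCO2H (excess), CH2Cl2/(CF3)2CHOH, −20 °C; solution used cold at once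
Reagents that add atoms: propanoic acid (2), CCC(=O)O
Why: Proposed new method: the iodoarene is oxidised in situ to a chiral bis(propanoyloxy) aryl iodane of trivalent iodine, eugenol binds to iodine through the phenol oxygen, and a propanoate ligand is delivered to the methoxy-bearing ortho carbon (the position that best carries positive charge) with loss of the iodoarene, the C2-symmetric lactamide arms of the chosen enantiomer shielding one face so that the ketal carbon should form as (S); the closest known reactions are the Wessely-type ortho-acyloxylation of 2-methoxyphenols by PhI(OAc)2 and the enantioselective spirolactonisation of phenols by this class of chiral iodoarene catalyst, in which the carboxylate is tethered.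

Step 2
Reactants: 3 (1S)-1-methoxy-6-oxo-3-(prop-2-en-1-yl)cyclohexa-2,4-dien-1-yl propanoate
Product: 6 2-[(1S)-3-methoxy-4-oxo-1-(prop-2-en-1-yl)cyclohexa-2,5-dien-1-yl]propanoic acid (both epimers at C-2 of the acid), via silyl ketene acetal 4 (not isolated), via trimethylsilyl ester 5 (not isolated)
Conditions: LiN(SiMe3)2, Me3SiCl/Et3N (premixed, present from the start), THF, −95 → 0 °C; then aq. citric acid, 0 °C
Reagents that add atoms: none
Why: Proposed new method: LiN(SiMe3)2 with Me3SiCl present from the start should convert the propanoate of 3 into silyl ketene acetal 4 before the transient enolate can attack the neighbouring dienone carbonyl, and 4 then undergoes an Ireland–Claisen [3,3] shift through the 3-oxa-1,5-diene C=C(OSi)–O–C5–C4=C3a. The shift breaks the C5–O bond and forms C3–C3a at the allyl-bearing ring carbon; the closest known reactions are the Ireland–Claisen rearrangement of tertiary and cyclohexenyl allylic esters to quaternary carbons and the thermal sigmatropic acyloxy shifts of ortho-quinol acetates, which show that this allylic system is pericyclically active, and what is new is the ester-enolate variant on a 6-acyloxycyclohexa-2,4-dienone. No ring is closed. The quaternary centre C3a is controlled by the ketal centre, because the ketene acetal is held through oxygen on one face of the ring and can only bond suprafacially, so the (S)-ketal gives (S)-C3a with the allyl group pushed to the opposite face. The second new centre (C-2 of the acid, later C3) is not controlled and need not be, since it is equilibrated in step 4. Regioselectivity is secured by the structure, as C3a is the only terminus of the one allylic system on the ketal carbon, and chemoselectivity rests on the dienone having no enolisable hydrogen and on the internal silyl quench. The driving force is large, because a linearly conjugated ketal-dienone becomes a cross-conjugated 2-methoxy-dienone and an ester carbonyl is gained, so the shift should run below 0 °C and not revert. Mild hydrolysis of silyl ester 5 gives acid 6.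

Step 3
Reactants: 6 2-[(1S)-3-methoxy-4-oxo-1-(prop-2-en-1-yl)cyclohexa-2,5-dien-1-yl]propanoic acid; 7 (3,4-dimethoxyphenyl)magnesium bromide
Product: 9 (4S)-4-[1-(3,4-dimethoxyphenyl)-1-oxopropan-2-yl]-2-methoxy-4-(prop-2-en-1-yl)cyclohexa-2,5-dien-1-one (both epimers at the side-chain CH), via acid chloride 8 (not isolated)
Conditions: 1-chloro-N,N,2-trimethylprop-1-en-1-amine, CH2Cl2, 0 °C; then 7 + ZnCl2 (THF, 0 °C), Pd(PPh3)4 (5 mol %), THF, 0 °C → rt
Reagents that add atoms: (3,4-dimethoxyphenyl)magnesium bromide (7), COc1ccc([Mg]Br)cc1OC
Why: The chloroenamine makes the acid chloride without acid or base, and Negishi acylation with zerovalent palladium couples it with the arylzinc reagent, which does not add to the dienone carbonyl or to its β-carbons; the quaternary centre is untouched and the configuration of the α-carbon is irrelevant.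

Step 4
Reactants: 9 (4S)-4-[1-(3,4-dimethoxyphenyl)-1-oxopropan-2-yl]-2-methoxy-4-(prop-2-en-1-yl)cyclohexa-2,5-dien-1-one
Product: 12 (2S,3R,3aR,7aS)-2-(3,4-dimethoxyphenyl)-5-methoxy-3-methyl-3a-(prop-2-en-1-yl)-3,3a,7,7a-tetrahydro-1-benzofuran-6(2H)-one, via cyclic methyl ketal 10 (not isolated), via oxocarbenium ion 11 (not isolated)
Conditions: MeOH (2 equiv), Et3SiH (3 equiv), BF3·OEt2 (2 equiv), CH2Cl2, −78 → −40 °C; aq. NaHCO3
Reagents that add atoms: none
Why: The methyl hemiketal of the aryl ketone adds through oxygen to C7a of the unsubstituted, more electrophilic enone arm (5-exo oxa-Michael addition, which can only give the cis ring fusion and so sets C7a from C3a), BF3 ionises ketal 10 to oxocarbenium ion 11, whose C3 epimers interconvert through the cyclic enol ether, and Et3SiH reduces it (reductive etherification). Hydride should add anti to the C3 methyl group and from the convex face (the face of H-7a and the allyl group, away from the carbocycle), so the epimer with methyl on the concave face is drained and the aryl and methyl groups end cis on that face.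

## Compound list

1 | 2-methoxy-4-(prop-2-en-1-yl)phenol (eugenol) | C=CCc1ccc(O)c(OC)c1 | starting material
2 | propanoic acid | CCC(=O)O | starting material
3 | (1S)-1-methoxy-6-oxo-3-(prop-2-en-1-yl)cyclohexa-2,4-dien-1-yl propanoate | CCC(=O)O[C@@]1(OC)C=C(CC=C)C=CC1=O | intermediate
4 | (6S)-6-methoxy-4-(prop-2-en-1-yl)-6-{[1-(trimethylsilyloxy)prop-1-en-1-yl]oxy}cyclohexa-2,4-dien-1-one | CC=C(O[Si](C)(C)C)O[C@@]1(OC)C=C(CC=C)C=CC1=O | intermediate
5 | trimethylsilyl 2-[(1S)-3-methoxy-4-oxo-1-(prop-2-en-1-yl)cyclohexa-2,5-dien-1-yl]propanoate | C=CC[C@@]1(C(C)C(=O)O[Si](C)(C)C)C=C(OC)C(=O)C=C1 | intermediate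
6 | 2-[(1S)-3-methoxy-4-oxo-1-(prop-2-en-1-yl)cyclohexa-2,5-dien-1-yl]propanoic acid (both epimers at C-2 of the acid) | C=CC[C@@]1(C(C)C(=O)O)C=C(OC)C(=O)C=C1 | intermediate
7 | (3,4-dimethoxyphenyl)magnesium bromide | COc1ccc([Mg]Br)cc1OC | starting material
8 | 2-[(1S)-3-methoxy-4-oxo-1-(prop-2-en-1-yl)cyclohexa-2,5-dien-1-yl]propanoyl chloride | C=CC[C@@]1(C(C)C(Cl)=O)C=C(OC)C(=O)C=C1 | intermediate
9 | (4S)-4-[1-(3,4-dimethoxyphenyl)-1-oxopropan-2-yl]-2-methoxy-4-(prop-2-en-1-yl)cyclohexa-2,5-dien-1-one (both epimers at the side-chain CH) | C=CC[C@@]1(C(C)C(=O)c2ccc(OC)c(OC)c2)C=C(OC)C(=O)C=C1 | intermediate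
10 | (3aS,7aS)-2-(3,4-dimethoxyphenyl)-2,5-dimethoxy-3-methyl-3a-(prop-2-en-1-yl)-3,3a,7,7a-tetrahydro-1-benzofuran-6(2H)-one (epimers at C2 and C3) | C=CC[C@@]12C=C(OC)C(=O)C[C@@H]1OC(OC)(c1ccc(OC)c(OC)c1)C2C | intermediate
11 | (3aS,7aS)-2-(3,4-dimethoxyphenyl)-5-methoxy-3-methyl-6-oxo-3a-(prop-2-en-1-yl)-3a,6,7,7a-tetrahydro-3H-1-benzofuran-1-ium (C3 epimers in equilibrium) | C=CC[C@@]12C=C(OC)C(=O)C[C@@H]1[O+]=C(c1ccc(OC)c(OC)c1)C2C | intermediate
12 | (2S,3R,3aR,7aS)-2-(3,4-dimethoxyphenyl)-5-methoxy-3-methyl-3a-(prop-2-en-1-yl)-3,3a,7,7a-tetrahydro-1-benzofuran-6(2H)-one | C=CC[C@@]12C=C(OC)C(=O)C[C@@H]1O[C@H](c1ccc(OC)c(OC)c1)[C@@H]2C | target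

Total step count: 4. Longest linear sequence: 4 steps (1 → 3 → 6 → 9 → 12).

## Steps least certain to work

**Step 2 (key step, Proposed new method).**
- What may go wrong: attack of the ester enolate on the adjacent dienone carbonyl before it is silylated (intramolecular aldol towards a butenolide), or ionisation of the ketal with loss of propanoate and rearomatisation.
- Fallback: an allyl-migration (Cope) relay that sets out from 2 and comes back at 9.
  - 2 acylates 1,2-dimethoxybenzene in polyphosphoric acid (Friedel–Crafts) to give 1-(3,4-dimethoxyphenyl)propan-1-one F1.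
  - Palladium-catalysed α-arylation of F1 with 4-bromo-2-methoxyphenol (Pd(OAc)2, P(t-Bu)3, excess LiN(SiMe3)2) gives 1-(3,4-dimethoxyphenyl)-2-(4-hydroxy-3-methoxyphenyl)propan-1-one F2.
  - Oxidative allylation of F2 at the methoxy-bearing ortho carbon with PhI(OCOCF3)2 and allyltrimethylsilane gives racemic 4-[1-(3,4-dimethoxyphenyl)-1-oxopropan-2-yl]-6-methoxy-6-(prop-2-en-1-yl)cyclohexa-2,4-dien-1-one F3.
  - Gentle warming in toluene moves the allyl group from C5 to C3a by a Cope shift to give racemic 4-[1-(3,4-dimethoxyphenyl)-1-oxopropan-2-yl]-2-methoxy-4-(prop-2-en-1-yl)cyclohexa-2,5-dien-1-one F4.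
  - Preparative chromatography of F4 on a chiral stationary phase supplies 9.

**Step 1 (Proposed new method).**
- What may go wrong: poor facial selectivity in the transfer of propanoate from iodine to carbon, competing attack at the para carbon, and Diels–Alder dimerisation of the dienone on standing.
- Fallback: sets out from 1 and comes back at 3. Oxidation of 1 with PhI(OCOEt)2 in CH2Cl2 at −78 °C (Wessely-type acyloxylation without a chiral catalyst) gives racemic 1-methoxy-6-oxo-3-(prop-2-en-1-yl)cyclohexa-2,4-dien-1-yl propanoate F5. Its enantiomers are separated cold by preparative chromatography on a chiral stationary phase to give 3.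

**Step 4.**
- What may go wrong: acid-induced migration of the allyl group in the cross-conjugated dienone before the ring has closed, hydride delivery from the concave face or incomplete equilibration at C3, closure onto the methoxy-bearing enone arm, and over-reduction of the benzylic C2–O bond.
- Fallback: sets out from 9 and comes back at 12, closing the ring under base before any acid is present. KN(SiMe3)2 with 18-crown-6 in THF at −78 °C makes the aryl ketone enolate, which can reach the dienone only through oxygen (5-exo), and a quench with AcOH gives (3aS,7aS)-2-(3,4-dimethoxyphenyl)-5-methoxy-3-methyl-3a-(prop-2-en-1-yl)-7,7a-dihydro-1-benzofuran-6(3aH)-one F6. Ionic hydrogenation of this cyclic enol ether (Et3SiH, CF3CO2H, CH2Cl2, −78 °C) then gives 12 through the same oxocarbenium ion 11.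

**Step 3.**
- What may go wrong: cyclisation of the acid onto its own dienone (intramolecular oxa-Michael lactonisation) during activation, and slow acylation at the hindered carbonyl.
- Fallback: sets out from 6 and comes back at 9 without an acid chloride. Pivalic anhydride forms the mixed anhydride 2-[(1S)-3-methoxy-4-oxo-1-(prop-2-en-1-yl)cyclohexa-2,5-dien-1-yl]propanoic 2,2-dimethylpropanoic anhydride F7 in situ, and this is coupled with (3,4-dimethoxyphenyl)boronic acid under Pd(OAc)2/P(4-MeOC6H4)3 in wet THF to give 9.

## Further compounds

F1 | step 2 | 1-(3,4-dimethoxyphenyl)propan-1-one | CCC(=O)c1ccc(OC)c(OC)c1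
F2 | step 2 | rac-1-(3,4-dimethoxyphenyl)-2-(4-hydroxy-3-methoxyphenyl)propan-1-one | CC(C(=O)c1ccc(OC)c(OC)c1)c1ccc(O)c(OC)c1
F3 | step 2 | rac-4-[1-(3,4-dimethoxyphenyl)-1-oxopropan-2-yl]-6-methoxy-6-(prop-2-en-1-yl)cyclohexa-2,4-dien-1-one | C=CCC1(OC)C=C(C(C)C(=O)c2ccc(OC)c(OC)c2)C=CC1=O
F4 | step 2 | rac-4-[1-(3,4-dimethoxyphenyl)-1-oxopropan-2-yl]-2-methoxy-4-(prop-2-en-1-yl)cyclohexa-2,5-dien-1-one | C=CCC1(C(C)C(=O)c2ccc(OC)c(OC)c2)C=C(OC)C(=O)C=C1
F5 | step 1 | rac-1-methoxy-6-oxo-3-(prop-2-en-1-yl)cyclohexa-2,4-dien-1-yl propanoate | CCC(=O)OC1(OC)C=C(CC=C)C=CC1=O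
F6 | step 4 | (3aS,7aS)-2-(3,4-dimethoxyphenyl)-5-methoxy-3-methyl-3a-(prop-2-en-1-yl)-7,7a-dihydro-1-benzofuran-6(3aH)-one | C=CC[C@@]12C=C(OC)C(=O)C[C@@H]1OC(c1ccc(OC)c(OC)c1)=C2C
F7 | step 3 | 2-[(1S)-3-methoxy-4-oxo-1-(prop-2-en-1-yl)cyclohexa-2,5-dien-1-yl]propanoic 2,2-dimethylpropanoic anhydride | C=CC[C@@]1(C(C)C(=O)OC(=O)C(C)(C)C)C=C(OC)C(=O)C=C1
A1 | alternative 1 | (1S,2R)-1-(3,4-dimethoxyphenyl)-2-(4-hydroxy-3-methoxyphenyl)propan-1-ol | O[C@H](c1ccc(OC)c(OC)c1)[C@H](C)c1ccc(O)c(OC)c1
A2 | alternative 1 | (4R)-4-[(1S,2R)-1-(3,4-dimethoxyphenyl)-1-hydroxypropan-2-yl]-2-methoxy-4-(prop-2-en-1-yl)cyclohexa-2,5-dien-1-one | C=CC[C@@]1([C@@H](C)[C@H](O)c2ccc(OC)c(OC)c2)C=C(OC)C(=O)C=C1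
A3 | alternative 2 | (2S,3R,3aR)-2-(3,4-dimethoxyphenyl)-5-methoxy-3-methyl-3a-(prop-2-en-1-yl)-3,3a-dihydro-1-benzofuran-6(2H)-one | C=CC[C@@]12C=C(OC)C(=O)C=C1O[C@H](c1ccc(OC)c(OC)c1)[C@@H]2C
A4 | alternative 3 | (6R)-6-[2-(3,4-dimethoxyphenyl)-2-oxoethyl]-3,4,4-trimethoxy-6-(prop-2-en-1-yl)cyclohex-2-en-1-one | C=CC[C@@]1(CC(=O)c2ccc(OC)c(OC)c2)CC(OC)(OC)C(OC)=CC1=O
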